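**Retrosynthetic overview**
1. The cis-fused 12,8β-lactone and the 9α-OH come from one event: 5-exo, trans-diaxial opening of an 8α,9α-epoxide by the C12 acid (from a Δ8 olefin masked as the C9 enol triflate, and an isopropenyl group oxidised to the acrylic acid).
2. The 1β,4β-oxa-bridge comes from transannular oxymercuration of a 1β-hydroxy-4(15)-ene in a trans-decalin.
3. C5 (α-H) and C6 (α-O) come from conjugate borylation of a Δ5-en-4-one, which makes C5 trigonal and so corrects the cis ring fusion of the cycloaddition.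
4. Ring A is made in the key step, a Lewis-acid Diels–Alder reaction of (S)-carvone with a 1-silyloxybutadiene anti to the isopropenyl group; this sets C10, and every other centre is relayed from C7/C10.
5. Order of ring formation: ring B (bought) → ring A ([4+2]) → oxa-bridge → lactone.

Assumption: eudesmane numbering is used (ring A C1–C5/C10, ring B C5–C10, C11–C13 on C7, C14 = methyl on C10, C15 = carbon on C4); β is the face of the C10 methyl, and every intermediate keeps 7α-H (side chain β) and 10β-CH3.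

**Step 1**
Reactants: 1 (S)-(+)-carvone; 2 (E)-1-(trimethylsilyloxy)buta-1,3-diene
Product: 4 1α-hydroxy-15-nor-5β-eudesma-2,11(13)-dien-9-one, via TMS ether adduct 3 (not isolated)
Conditions: EtAlCl2 (0.3 equiv), toluene, −30 → 0 °C; then 1 M HCl, THF, 0 °C
Reagents that add atoms: none
Why: Lewis-acid-catalysed Diels–Alder reaction in which the oxygenated diene terminus bonds to the α-carbon ("ortho" rule) and the diene adds anti to the C7 isopropenyl group, setting the 10β-methyl quaternary centre and a cis ring fusion, while the C1 carbinol configuration is irrelevant because it is oxidised in step 2.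

**Step 2**
Reactants: 4 1α-hydroxy-15-nor-5β-eudesma-2,11(13)-dien-9-one
Product: 5 15-nor-5β-eudesma-2,11(13)-diene-1,9-dione
Conditions: Dess–Martin periodinane, CH2Cl2, rt
Reagents that add atoms: none
Why: Dess–Martin oxidation of the allylic alcohol gives the ring-A enone and removes the C1 stereocentre.

**Step 3**
Reactants: 5 15-nor-5β-eudesma-2,11(13)-diene-1,9-dione
Product: 6 1-oxo-15-nor-5β-eudesma-2,8,11(13)-trien-9-yl trifluoromethanesulfonate
Conditions: KHMDS, THF, −78 °C; then PhNTf2, −78 → 0 °C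
Reagents that add atoms: N-phenyl-bis(trifluoromethanesulfonimide), O=S(=O)(N(c1ccccc1)S(=O)(=O)C(F)(F)F)C(F)(F)F
Why: Kinetic enolisation is possible only toward C8 (C10 is quaternary and the enone has no α′-H), so enol triflate formation masks the C9 ketone as the future Δ8 olefin.

**Step 4**
Reactants: 6 1-oxo-15-nor-5β-eudesma-2,8,11(13)-trien-9-yl trifluoromethanesulfonate
Product: 7 1,4-dioxo-15-nor-5β-eudesma-2,8,11(13)-trien-9-yl trifluoromethanesulfonate
Conditions: Rh2(cap)4 (1 mol%), t-BuOOH (70% aq., 5 equiv), DCE, 40 °C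
Reagents that add atoms: tert-butyl hydroperoxide, CC(C)(C)OO
Why: Dirhodium-caprolactamate-catalysed allylic (γ) C–H oxidation turns the activated C4 methylene of the enone into a ketone, giving the 2-ene-1,4-dione.

**Step 5**
Reactants: 7 1,4-dioxo-15-nor-5β-eudesma-2,8,11(13)-trien-9-yl trifluoromethanesulfonate
Product: 9 1,4-dioxo-15-noreudesma-2,5,8,11(13)-tetraen-9-yl trifluoromethanesulfonate, via silyl dienol ether 8 (not isolated)
Conditions: TMSOTf, Et3N, CH2Cl2, 0 °C; concentrate; Pd(OAc)2 (1.05 equiv), MeCN, rt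
Reagents that add atoms: none
Why: The only enolisable hydrogen is H5, so soft enolisation followed by Saegusa–Ito dehydrogenation installs C5=C6 regiospecifically and erases the cis-fused C5 centre.

**Step 6**
Reactants: 9 1,4-dioxo-15-noreudesma-2,5,8,11(13)-tetraen-9-yl trifluoromethanesulfonate
Product: 10 1,4-dioxo-15-noreudesma-5,8,11(13)-trien-9-yl trifluoromethanesulfonate
Conditions: Zn dust, AcOH, rt, short reaction time
Reagents that add atoms: none
Why: Zinc/acetic acid conjugate reduction saturates only the doubly activated C2=C3 bond of the ene-1,4-dione, leaving the Δ5-en-4-one, the enol triflate and the isopropenyl group.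

**Step 7**
Reactants: 10 1,4-dioxo-15-noreudesma-5,8,11(13)-trien-9-yl trifluoromethanesulfonate
Product: 11 1β-hydroxy-4-oxo-15-noreudesma-5,8,11(13)-trien-9-yl trifluoromethanesulfonate
Conditions: NaBH4 (0.3 equiv), EtOH, −20 °C
Reagents that add atoms: none
Why: As with the Wieland–Miescher ketone, borohydride reduces the saturated C1 ketone chemoselectively in the presence of the enone, with hydride arriving anti to the angular methyl to give the 1β (equatorial) alcohol.

**Step 8**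
Reactants: 11 1β-hydroxy-4-oxo-15-noreudesma-5,8,11(13)-trien-9-yl trifluoromethanesulfonate
Product: 12 1β-hydroxy-4-oxo-6α-(4,4,5,5-tetramethyl-1,3,2-dioxaborolan-2-yl)-15-nor-5α-eudesma-8,11(13)-dien-9-yl trifluoromethanesulfonate
Conditions: B2pin2 (1.1 equiv), CuCl (5 mol%), DPEphos (5 mol%), NaOt-Bu (5 mol%), MeOH (2 equiv), THF, 0 °C → rt
Reagents that add atoms: bis(pinacolato)diboron, CC1(C)OB(OC1(C)C)B1OC(C)(C)C(C)(C)O1
Why: Copper-catalysed conjugate borylation delivers boron to C6 from the α face (anti to the axial C10 methyl and the C7 side chain), and the epimerisable C5 centre α to the ketone settles as the trans-fused 5α-H isomer.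

**Step 9**
Reactants: 12 1β-hydroxy-4-oxo-6α-(pinacolboryl)-15-nor-5α-eudesma-8,11(13)-dien-9-yl trifluoromethanesulfonate
Product: 13 1β-hydroxy-6α-(4,4,5,5-tetramethyl-1,3,2-dioxaborolan-2-yl)-5α-eudesma-4(15),8,11(13)-trien-9-yl trifluoromethanesulfonate
Conditions: Zn, CH2Br2, TiCl4, THF/CH2Cl2, 0 °C → rt
Reagents that add atoms: dibromomethane, BrCBr
Why: Lombardo methylenation with a non-basic gem-dimetallic reagent converts the only ketone into the 4(15)-exocyclic olefin without epimerising C5.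

**Step 10**
Reactants: 13 1β-hydroxy-6α-(pinacolboryl)-5α-eudesma-4(15),8,11(13)-trien-9-yl trifluoromethanesulfonate
Product: 15 1β,4β-epoxy-6α-(4,4,5,5-tetramethyl-1,3,2-dioxaborolan-2-yl)-5α-eudesma-8,11(13)-dien-9-yl trifluoromethanesulfonate, via organomercurial 14 (not isolated)
Conditions: Hg(OCOCF3)2 (1.05 equiv), CH2Cl2, −20 °C; then NaBH4, 3 M NaOH, 0 °C
Reagents that add atoms: none
Why: Intramolecular oxymercuration–demercuration in which the 1β-hydroxyl attacks the mercurinium ion of the 4(15)-olefin at the tertiary carbon (Markovnikov) from the β face, closing the oxa-bridge and leaving C15 as the 4α-methyl group.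

**Step 11**
Reactants: 15 1β,4β-epoxy-6α-(pinacolboryl)-5α-eudesma-8,11(13)-dien-9-yl trifluoromethanesulfonate
Product: 16 1β,4β-epoxy-6α-hydroxy-5α-eudesma-8,11(13)-dien-9-yl trifluoromethanesulfonate
Conditions: NaBO3·4H2O, THF/H2O, rt
Reagents that add atoms: sodium perborate, O=BO[O-].[Na+]
Why: Oxidation of the C–B bond by perborate proceeds by 1,2-migration with retention, unveiling the 6α-hydroxyl.

**Step 12**
Reactants: 16 1β,4β-epoxy-6α-hydroxy-5α-eudesma-8,11(13)-dien-9-yl trifluoromethanesulfonate; 17 angelic acid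
Product: 18 6α-angeloyloxy-1β,4β-epoxy-5α-eudesma-8,11(13)-dien-9-yl trifluoromethanesulfonate
Conditions: 17, 2,4,6-Cl3C6H2COCl, Et3N, toluene, rt; then 16, 80 °C
Reagents that add atoms: none
Why: Yamaguchi esterification through the mixed anhydride acylates the only free hydroxyl with angelic acid without Z→E isomerisation.

**Step 13**
Reactants: 18 6α-angeloyloxy-1β,4β-epoxy-5α-eudesma-8,11(13)-dien-9-yl trifluoromethanesulfonate
Product: 19 6α-angeloyloxy-1β,4β-epoxy-12-hydroxy-5α-eudesma-8,11(13)-dien-9-yl trifluoromethanesulfonate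
Conditions: SeO2 (0.3 equiv), t-BuOOH, CH2Cl2, rt
Reagents that add atoms: tert-butyl hydroperoxide, CC(C)(C)OO (terminal oxidant; oxygen is delivered through catalytic selenium dioxide, O=[Se]=O)
Why: Selenium-dioxide allylic oxidation (ene reaction then [2,3]-sigmatropic shift) hydroxylates the methyl group of the isopropenyl unit, the only electron-rich olefin left.

**Step 14**
Reactants: 19 6α-angeloyloxy-1β,4β-epoxy-12-hydroxy-5α-eudesma-8,11(13)-dien-9-yl trifluoromethanesulfonate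
Product: 20 6α-angeloyloxy-1β,4β-epoxy-9-(trifluoromethanesulfonyloxy)-5α-eudesma-8,11(13)-dien-12-oic acid
Conditions: TEMPO (cat.), NaOCl (cat.), NaClO2, MeCN/pH 6.7 phosphate buffer, 35 °C
Reagents that add atoms: sodium chlorite, [Na+].[O-]Cl=O
Why: TEMPO/chlorite oxidation takes the primary allylic alcohol through the aldehyde to the α-substituted acrylic acid without touching the electron-poor olefins.

**Step 15**
Reactants: 20 6α-angeloyloxy-1β,4β-epoxy-9-(trifluoromethanesulfonyloxy)-5α-eudesma-8,11(13)-dien-12-oic acid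
Product: 21 6α-angeloyloxy-1β,4β-epoxy-5α-eudesma-8,11(13)-dien-12-oic acid
Conditions: Pd(OAc)2 (5 mol%), PPh3 (10 mol%), HCO2H, n-Bu3N, DMF, 60 °C
Reagents that add atoms: none
Why: Palladium-catalysed formate reduction of the enol triflate (oxidative addition, decarboxylative hydride transfer, reductive elimination) releases the Δ8 olefin.

**Step 16**
Reactants: 21 6α-angeloyloxy-1β,4β-epoxy-5α-eudesma-8,11(13)-dien-12-oic acid
Product: 23 6α-angeloyloxy-1β,4β-epoxy-9α-hydroxy-5α-eudesm-11(13)-en-12,8β-olide (target), via epoxy acid 22 (not isolated)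
Conditions: m-CPBA, CH2Cl2, 0 °C → rt
Reagents that add atoms: meta-chloroperoxybenzoic acid, OOC(=O)c1cccc(Cl)c1
Why: Prilezhaev epoxidation of the only electron-rich olefin occurs anti to the C10 methyl (α face), and the C12 carboxyl then opens the epoxide at C8 in a 5-exo, trans-diaxial manner with inversion, giving the cis-fused 12,8β-lactone and the 9α-hydroxyl.

**Compound list**
1 | (S)-(+)-carvone, (5S)-2-methyl-5-(prop-1-en-2-yl)cyclohex-2-en-1-one | CC1=CC[C@@H](CC1=O)C(C)=C | starting material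
2 | (E)-1-(trimethylsilyloxy)buta-1,3-diene | C=C/C=C/O[Si](C)(C)C | starting material
3 | 1α-(trimethylsilyloxy)-15-nor-5β-eudesma-2,11(13)-dien-9-one (cis-fused adduct) | C[Si](C)(C)O[C@H]1C=CC[C@H]2C[C@H](C(C)=C)CC(=O)[C@@]12C | intermediate
4 | 1α-hydroxy-15-nor-5β-eudesma-2,11(13)-dien-9-one | O[C@H]1C=CC[C@H]2C[C@H](C(C)=C)CC(=O)[C@@]12C | intermediate
5 | 15-nor-5β-eudesma-2,11(13)-diene-1,9-dione | O=C1C=CC[C@H]2C[C@H](C(C)=C)CC(=O)[C@@]12C | intermediate
6 | 1-oxo-15-nor-5β-eudesma-2,8,11(13)-trien-9-yl trifluoromethanesulfonate | O=C1C=CC[C@H]2C[C@H](C(C)=C)C=C(OS(=O)(=O)C(F)(F)F)[C@@]12C | intermediate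
7 | 1,4-dioxo-15-nor-5β-eudesma-2,8,11(13)-trien-9-yl trifluoromethanesulfonate | O=C1C=CC(=O)[C@H]2C[C@H](C(C)=C)C=C(OS(=O)(=O)C(F)(F)F)[C@@]12C | intermediate
8 | 1-oxo-4-(trimethylsilyloxy)-15-noreudesma-2,4,8,11(13)-tetraen-9-yl trifluoromethanesulfonate | O=C1C=CC(O[Si](C)(C)C)=C2C[C@H](C(C)=C)C=C(OS(=O)(=O)C(F)(F)F)[C@@]12C | intermediate
9 | 1,4-dioxo-15-noreudesma-2,5,8,11(13)-tetraen-9-yl trifluoromethanesulfonate | O=C1C=CC(=O)C2=C[C@H](C(C)=C)C=C(OS(=O)(=O)C(F)(F)F)[C@@]12C | intermediate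
10 | 1,4-dioxo-15-noreudesma-5,8,11(13)-trien-9-yl trifluoromethanesulfonate | O=C1CCC(=O)C2=C[C@H](C(C)=C)C=C(OS(=O)(=O)C(F)(F)F)[C@@]12C | intermediate
11 | 1β-hydroxy-4-oxo-15-noreudesma-5,8,11(13)-trien-9-yl trifluoromethanesulfonate | O[C@@H]1CCC(=O)C2=C[C@H](C(C)=C)C=C(OS(=O)(=O)C(F)(F)F)[C@@]12C | intermediate
12 | 1β-hydroxy-4-oxo-6α-(pinacolboryl)-15-nor-5α-eudesma-8,11(13)-dien-9-yl trifluoromethanesulfonate | O[C@@H]1CCC(=O)[C@@H]2[C@@H](B3OC(C)(C)C(C)(C)O3)[C@H](C(C)=C)C=C(OS(=O)(=O)C(F)(F)F)[C@@]12C | intermediate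
13 | 1β-hydroxy-6α-(pinacolboryl)-5α-eudesma-4(15),8,11(13)-trien-9-yl trifluoromethanesulfonate | O[C@@H]1CCC(=C)[C@@H]2[C@@H](B3OC(C)(C)C(C)(C)O3)[C@H](C(C)=C)C=C(OS(=O)(=O)C(F)(F)F)[C@@]12C | intermediate
14 | [1β,4β-epoxy-6α-(pinacolboryl)-9-(trifluoromethanesulfonyloxy)-5α-eudesma-8,11(13)-dien-15-yl]mercury(II) trifluoroacetate | O=C(O[Hg]C[C@@]12CC[C@@H](O1)[C@]3(C)C(OS(=O)(=O)C(F)(F)F)=C[C@@H](C(C)=C)[C@H](B4OC(C)(C)C(C)(C)O4)[C@@H]23)C(F)(F)F | intermediate
15 | 1β,4β-epoxy-6α-(pinacolboryl)-5α-eudesma-8,11(13)-dien-9-yl trifluoromethanesulfonate (4α-methyl) | C[C@@]12CC[C@@H](O1)[C@]3(C)C(OS(=O)(=O)C(F)(F)F)=C[C@@H](C(C)=C)[C@H](B4OC(C)(C)C(C)(C)O4)[C@@H]23 | intermediate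
16 | 1β,4β-epoxy-6α-hydroxy-5α-eudesma-8,11(13)-dien-9-yl trifluoromethanesulfonate | C[C@@]12CC[C@@H](O1)[C@]3(C)C(OS(=O)(=O)C(F)(F)F)=C[C@@H](C(C)=C)[C@H](O)[C@@H]23 | intermediate
17 | angelic acid, (Z)-2-methylbut-2-enoic acid | C/C=C(/C)C(=O)O | starting material
18 | 6α-angeloyloxy-1β,4β-epoxy-5α-eudesma-8,11(13)-dien-9-yl trifluoromethanesulfonate | C[C@@]12CC[C@@H](O1)[C@]3(C)C(OS(=O)(=O)C(F)(F)F)=C[C@@H](C(C)=C)[C@H](OC(=O)/C(C)=C\C)[C@@H]23 | intermediate
19 | 6α-angeloyloxy-1β,4β-epoxy-12-hydroxy-5α-eudesma-8,11(13)-dien-9-yl trifluoromethanesulfonate | C[C@@]12CC[C@@H](O1)[C@]3(C)C(OS(=O)(=O)C(F)(F)F)=C[C@@H](C(=C)CO)[C@H](OC(=O)/C(C)=C\C)[C@@H]23 | intermediate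
20 | 6α-angeloyloxy-1β,4β-epoxy-9-(trifluoromethanesulfonyloxy)-5α-eudesma-8,11(13)-dien-12-oic acid | C[C@@]12CC[C@@H](O1)[C@]3(C)C(OS(=O)(=O)C(F)(F)F)=C[C@@H](C(=C)C(=O)O)[C@H](OC(=O)/C(C)=C\C)[C@@H]23 | intermediate
21 | 6α-angeloyloxy-1β,4β-epoxy-5α-eudesma-8,11(13)-dien-12-oic acid | C[C@@]12CC[C@@H](O1)[C@]3(C)C=C[C@@H](C(=C)C(=O)O)[C@H](OC(=O)/C(C)=C\C)[C@@H]23 | intermediate
22 | 6α-angeloyloxy-1β,4β:8α,9α-diepoxy-5α-eudesm-11(13)-en-12-oic acid | C[C@@]12CC[C@@H](O1)[C@]3(C)[C@@H]4O[C@@H]4[C@@H](C(=C)C(=O)O)[C@H](OC(=O)/C(C)=C\C)[C@@H]23 | intermediate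
23 | 6α-angeloyloxy-1β,4β-epoxy-9α-hydroxy-5α-eudesm-11(13)-en-12,8β-olide (CNP0328162.1) | C=C1C(=O)O[C@H]2[C@@H]1[C@H](OC(=O)/C(C)=C\C)[C@@H]1[C@@](C)([C@@H]2O)[C@H]2CC[C@]1(C)O2 | target

**Totals and risks**
Total step count: 16. Longest linear sequence: 16 steps (from 1).

Steps most likely to fail:

Step 1. Carvone is a sluggish dienophile and a 1-silyloxydiene can divert to an open-chain Mukaiyama–Michael product under Lewis acid.

Step 4. The γ C–H oxidation must beat attack at the C7–H and at the isopropenyl methyl.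

Step 10. The bridge closes to a strained trans-fused 7-oxabicyclo[2.2.1]heptane, and Hg(II) can also engage the isopropenyl group. The fallback sets out from 13 and comes back at 15. Iodoetherification (N-iodosuccinimide, MeCN, 0 °C) gives 1β,4β-epoxy-15-iodo-6α-(pinacolboryl)-5α-eudesma-8,11(13)-dien-9-yl trifluoromethanesulfonate F1, and radical deiodination (Bu3SnH, AIBN, benzene, 80 °C) gives 15.

**Further compounds**
F1 | step 10 | 1β,4β-epoxy-15-iodo-6α-(pinacolboryl)-5α-eudesma-8,11(13)-dien-9-yl trifluoromethanesulfonate | IC[C@@]12CC[C@@H](O1)[C@]3(C)C(OS(=O)(=O)C(F)(F)F)=C[C@@H](C(C)=C)[C@H](B4OC(C)(C)C(C)(C)O4)[C@@H]23
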